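## Retrosynthetic overview

1. Feature: on ring B (C5–C10) the acetoxy-bearing C7 and the ring-fusion carbon C5 are 1,3-related. A ring B enone whose only stereocentre is this C–O carbon can therefore dictate C5, and through C5 the quaternary C10, while ring A (C1–C4, with the gem-dimethyl group on C4) is annulated.
2. Endgame: C7 acetate from the silyl ether; C8=C17 from a C8 ketone by methylenation; C8 ketone from the Δ8(9) alkene by hydroboration/oxidation, with C9 settled by equilibration; C9–C11 by Negishi coupling of a C9 enol triflate with the zinc reagent of the C11–C16 iodo ester (C13 from methyl hydrogen (R)-3-methylglutarate).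
3. Key disconnection: C4–C5 and C1–C10 are cut together, giving the 5-silyloxy-2-methylcyclohexenone and 4-methylpent-4-enal. In the forward sense this is a hydrogen-atom-transfer Giese addition and aldol closure in one flask, followed by removal of the C1 hydroxyl.
4. Ring B comes from the chiral pool: the isopropenyl group of (R)-carvone is exchanged for oxygen with retention (ozonolysis, Criegee rearrangement). The aldehyde comes from a Claisen rearrangement.
5. Ring order: ring B (from carvone) first, ring A second (step 5).

Key step: step 5

Remark: labdane numbering is used for all bicyclic compounds (ring A: C1–C5 and C10; ring B: C5–C10; C17 is the exocyclic methylene carbon). α is the face opposite to the C10 methyl group.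
Assumption: methyl hydrogen (R)-3-methylglutarate is bought as the single enantiomer. The facial selectivities in steps 5 and 12 are predictions.

## Route

Step 1
Reactants: 1 (R)-(−)-carvone
Product: 4 (5R)-5-acetoxy-2-methylcyclohex-2-enone, via methoxy hydroperoxide 2 (not isolated), via peroxyacetate 3 (not isolated)
Conditions: O3, CH2Cl2/MeOH, −78 °C, N2 purge; then Ac2O, Et3N, DMAP (catalytic), CH2Cl2, 0 °C to 40 °C
Reagents that add atoms: ozone, [O-][O+]=O; methanol, CO; acetic anhydride, CC(=O)OC(C)=O (held only in 3)
Why: Ozone cleaves the electron-rich isopropenyl alkene in preference to the enone, methanol traps the carbonyl oxide as 2, and acetylation to 3 sets off the Criegee rearrangement, in which the secondary ring carbon migrates from carbon to oxygen with retention, so that the (R) centre of carvone becomes the oxygen-bearing centre that will be C7.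

Step 2
Reactants: 4 (5R)-5-acetoxy-2-methylcyclohex-2-enone
Product: 5 (5R)-5-hydroxy-2-methylcyclohex-2-enone
Conditions: HCl (catalytic, as solution in MeOH), MeOH, 0 °C to rt
Reagents that add atoms: none
Why: Acid-catalysed transesterification removes the acetyl group without touching the C–O bond of the stereocentre and avoids the enolate that, under basic methanolysis, would expel acetate by E1cB elimination and aromatise the ring.

Step 3
Reactants: 5 (5R)-5-hydroxy-2-methylcyclohex-2-enone
Product: 6 (5R)-5-(tert-butyldimethylsilyloxy)-2-methylcyclohex-2-enone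
Conditions: TBSCl, imidazole, DMF, 0 °C to rt
Reagents that add atoms: tert-butyldimethylsilyl chloride, CC(C)(C)[Si](C)(C)Cl
Why: Imidazole-promoted silylation of a secondary alcohol takes place at oxygen with retention, and imidazole is too weak a base to trigger β-elimination.

Step 4
Reactants: 7 2-methylprop-2-en-1-ol; 8 ethyl vinyl ether
Product: 10 4-methylpent-4-enal, via methallyl vinyl ether 9 (not isolated)
Conditions: Hg(OAc)2 (3 mol %), excess 8, reflux; excess 8 distilled off; then 140 °C, sealed tube; distillation
Reagents that add atoms: none
Why: Mercury-catalysed transvinylation gives allyl vinyl ether 9, which on heating undergoes the aliphatic Claisen rearrangement, a [3,3]-sigmatropic shift that forms the future C2–C3 bond and gives the γ,δ-unsaturated aldehyde without creating a stereocentre.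

Step 5
Reactants: 6 (5R)-5-(tert-butyldimethylsilyloxy)-2-methylcyclohex-2-enone; 10 4-methylpent-4-enal
Product: 12 7α-(tert-butyldimethylsilyloxy)-1α-hydroxy-4,4,10β-trimethyl-trans-decalin-9-one (5α-H), via iron enolate 11 (not isolated)
Conditions: Fe(acac)3 (30 mol %), PhSiH3 (2.5 equiv), EtOH/ClCH2CH2Cl, 0 °C to rt, Ar; 10 (2 equiv) added slowly
Reagents that add atoms: none
Why: The iron hydride generated from Fe(acac)3 and PhSiH3 hands a hydrogen atom to the =CH2 terminus of 10 (Markovnikov sense), so that this carbon becomes one of the two C4 methyl groups and C4 becomes a tertiary nucleophilic radical; Giese addition of that radical to C5, the β-carbon of enone 6, is followed by reduction of the α-keto radical by divalent iron to enolate 11, which returns trivalent iron. Ring A is then closed when C10 of 11 adds to the C1 aldehyde at the end of the chain, a 6-(enolexo)-exo-trig aldol cyclisation, so that C4–C5 and C1–C10 are both made in one flask; the closest known reaction type is the iron-catalysed hydrogen-atom-transfer radical–polar crossover annulation of γ,δ-unsaturated aldehydes with cyclic enones. C5 is controlled by C7, because the bulky radical should enter axially on the half-chair of 6 that keeps the silyloxy group pseudo-equatorial and thus anti to it (1,3-trans), as is general for additions to 5-substituted cyclohexenones. C10 is controlled by C5 and by reversibility, because the aldolate cannot dehydrate at the quaternary C10, so retro-aldol/aldol exchange should drain a kinetically formed cis isomer into the trans-fused hydroxy ketone in which C1 and C4 are both equatorial on ring B. C1 is expected to carry the axial 1α-oxygen from a closed metal-bridged transition state, but this centre is erased in steps 6 and 7 and its configuration is not critical. The step needs hydrogen-atom transfer to the electron-rich 1,1-disubstituted alkene of 10 and not to the electron-poor enone, and cross-addition instead of simple reduction of the radical; the polarity match of radical and acceptor, the excess of 10 and its slow addition secure this, while aldehyde, ketone and silyl ether are inert to the iron hydride.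

Step 6
Reactants: 12 7α-(tert-butyldimethylsilyloxy)-1α-hydroxy-4,4,10β-trimethyl-trans-decalin-9-one
Product: 13 1α-O-(phenoxythiocarbonyl) derivative of 12
Conditions: PhOC(S)Cl, DMAP (2 equiv), MeCN, rt to 40 °C
Reagents that add atoms: O-phenyl chlorothionoformate, ClC(=S)Oc1ccccc1
Why: Acylation of the hindered axial alcohol by the DMAP-activated chlorothionoformate runs without alkoxide formation, so that neither retro-aldol cleavage nor E1cB loss of the C7 silyloxy group is provoked, and it gives the radical precursor for the Barton–McCombie reaction.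

Step 7
Reactants: 13 1α-O-(phenoxythiocarbonyl) derivative of 12
Product: 14 7α-(tert-butyldimethylsilyloxy)-4,4,10β-trimethyl-trans-decalin-9-one (5α-H)
Conditions: Bu3SnH (0.2 M), AIBN (catalytic), toluene, 90 °C
Reagents that add atoms: none
Why: In this Barton–McCombie deoxygenation the stannyl radical adds to sulfur, the C1–O bond fragments and the secondary C1 radical takes hydrogen from Bu3SnH, while a 1,2-acyl shift is disfavoured because the C10–C9 bond is equatorial, poorly aligned with the C1 radical orbital, and its migration would lead to a bridged skeleton.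

Step 8
Reactants: 14 7α-(tert-butyldimethylsilyloxy)-4,4,10β-trimethyl-trans-decalin-9-one
Product: 16 C9 enol triflate of 14 (Δ8(9); 7α-silyloxy; 5α-H; 10β-methyl), via potassium enolate 15 (not isolated)
Conditions: KN(SiMe3)2, THF, −78 °C; then N-(5-chloro-2-pyridyl)bis(trifluoromethanesulfonimide) (Comins reagent), −78 °C
Reagents that add atoms: KN(SiMe3)2, [K+].C[Si](C)(C)[N-][Si](C)(C)C (potassium held only in 15); N-(5-chloro-2-pyridyl)bis(trifluoromethanesulfonimide), O=S(=O)(N(c1ccc(Cl)cn1)S(=O)(=O)C(F)(F)F)C(F)(F)F
Why: C10 is quaternary, so the amide base can only remove a C8 proton and a single enolate 15 results, which the highly reactive pyridyl triflimide sulfonylates on oxygen at −78 °C faster than the poor leaving group silyloxide is lost by E1cB elimination.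

Step 9
Reactants: 17 methyl hydrogen (R)-3-methylglutarate
Product: 19 (4S)-4-methyltetrahydro-2H-pyran-2-one, via hydroxy acid 18 (not isolated)
Conditions: LiBH4, THF, 0 °C to reflux; then 2 M HCl, rt
Reagents that add atoms: none
Why: LiBH4 reduces the ester arm while the acid arm is shielded as its lithium carboxylate, and acidification lactonises 18; the stereocentre is not touched, and because the ester arm is the one reduced, the (R) half-ester maps onto (13S) of the target.

Step 10
Reactants: 19 (4S)-4-methyltetrahydro-2H-pyran-2-one
Product: 21 methyl (3R)-5-iodo-3-methylpentanoate, via silyl ester 20 (not isolated)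
Conditions: Me3SiI (1.1 equiv), CH2Cl2, rt; then MeOH, rt
Reagents that add atoms: iodotrimethylsilane, C[Si](C)(C)I; methanol, CO
Why: Me3SiI silylates the lactone carbonyl oxygen and iodide opens the ring by SN2 attack at the primary O–CH2 carbon, after which methanol, acidified by HI from the slight excess of Me3SiI, converts 20 into the methyl ester (Fischer esterification) without touching the stereocentre, whose descriptor changes to (R) only because iodine raises the priority of its arm.

Step 11
Reactants: 16 C9 enol triflate of 14; 21 methyl (3R)-5-iodo-3-methylpentanoate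
Product: 23 methyl (13S)-7α-(tert-butyldimethylsilyloxy)-17-norlabd-8-en-15-oate, via alkylzinc iodide 22 (not isolated)
Conditions: 21, Zn dust (activated with BrCH2CH2Br and Me3SiCl), LiCl, THF, 40 °C; then 16, PdCl2(dppf) (5 mol %), THF/NMP, 55 °C
Reagents that add atoms: zinc, [Zn] (held only in 22)
Why: In this Negishi coupling zinc inserts into the primary C–I bond without harm to the ester, zerovalent palladium adds oxidatively to the C9–O triflate bond, and the wide-bite-angle dppf ligand favours reductive elimination over β-hydride elimination after transmetalation, with no stereocentre touched.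

Step 12
Reactants: 23 methyl (13S)-7α-(tert-butyldimethylsilyloxy)-17-norlabd-8-en-15-oate
Product: 25 methyl (13S)-7α-(tert-butyldimethylsilyloxy)-8β-hydroxy-9β-H-17-norlabdan-15-oate (side chain 9α), via alkylborane 24 (not isolated)
Conditions: BH3·THF (3 equiv), THF, 0 °C to rt; then NaBO3·4H2O, THF/H2O, rt
Reagents that add atoms: borane–THF, B (boron held only in 24); sodium perborate, [Na+].[O-]OB=O
Why: Hydroboration is a syn anti-Markovnikov addition that puts boron on the less substituted C8 (also favoured by the inductive effect of the C7 oxygen) and is expected to occur anti to the pseudo-axial 7α-silyloxy group, on the β face, and perborate then replaces boron by oxygen with retention without saponifying the ester; both new centres are provisional, since C8 is oxidised in step 13 and C9 is corrected in step 14.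

Step 13
Reactants: 25 methyl (13S)-7α-(tert-butyldimethylsilyloxy)-8β-hydroxy-9β-H-17-norlabdan-15-oate
Product: 26 methyl (13S)-7α-(tert-butyldimethylsilyloxy)-8-oxo-9β-H-17-norlabdan-15-oate
Conditions: Dess–Martin periodinane, CH2Cl2, 0 °C to rt
Reagents that add atoms: none
Why: Dess–Martin oxidation converts the hindered secondary alcohol into the ketone under non-basic conditions, so that C7 keeps its configuration, and any 9α-H alcohol from α-face hydroboration would give 27 directly.

Step 14
Reactants: 26 methyl (13S)-7α-(tert-butyldimethylsilyloxy)-8-oxo-9β-H-17-norlabdan-15-oate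
Product: 27 methyl (13S)-7α-(tert-butyldimethylsilyloxy)-8-oxo-17-norlabdan-15-oate (9α-H; side chain 9β)
Conditions: DBU (0.3 equiv), toluene, rt, stopped when 26 is consumed
Reagents that add atoms: none
Why: In this base-catalysed epimerisation through the C8–C9 enolate the axial 9α side chain of 26 is syn-diaxial to the 7α-silyloxy group, so the equilibrium lies far on the side of 27 with the equatorial side chain, whereas the C7 proton of 27 is equatorial, poorly aligned with the carbonyl π system and shielded by the silyl group, so that with a catalytic amidine at room temperature the C7 centre should be kept.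

Step 15
Reactants: 27 methyl (13S)-7α-(tert-butyldimethylsilyloxy)-8-oxo-17-norlabdan-15-oate
Product: 28 methyl (13S)-7α-(tert-butyldimethylsilyloxy)labd-8(17)-en-15-oate
Conditions: Zn dust, CH2Br2, TiCl4, THF, −40 °C to 5 °C (reagent aged); then 27, CH2Cl2, 0 °C to rt
Reagents that add atoms: dibromomethane, BrCBr
Why: In the Takai–Lombardo methylenation the gem-dimetallic methylene reagent is not basic, so that C7 and C9 are not epimerised, and it does not attack esters, which makes it safer here than titanocene methylidene sources that could also methylenate the side-chain ester.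

Step 16
Reactants: 28 methyl (13S)-7α-(tert-butyldimethylsilyloxy)labd-8(17)-en-15-oate
Product: 29 methyl (13S)-7α-hydroxylabd-8(17)-en-15-oate
Conditions: HF·pyridine, pyridine, THF, 0 °C to rt
Reagents that add atoms: none
Why: The strong Si–F bond drives the desilylation, and pyridine-buffered HF leaves the methyl ester, the exocyclic alkene and the allylic C7–O bond untouched, so that the 7α configuration is retained.

Step 17
Reactants: 29 methyl (13S)-7α-hydroxylabd-8(17)-en-15-oate
Product: 30 methyl (13S)-7α-acetoxylabd-8(17)-en-15-oate (target)
Conditions: Ac2O, pyridine, DMAP (catalytic), CH2Cl2, rt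
Reagents that add atoms: acetic anhydride, CC(=O)OC(C)=O
Why: DMAP-catalysed acylation takes place at oxygen, so that the axial 7α-alcohol gives the 7α-acetate with retention and the target is reached.

## Compound list

1 | (R)-(−)-carvone | CC1=CC[C@@H](C(C)=C)CC1=O | starting material
2 | (5R)-5-(1-hydroperoxy-1-methoxyethyl)-2-methylcyclohex-2-enone (epimers at the peroxy carbon) | CC1=CC[C@@H](C(C)(OC)OO)CC1=O | intermediate
3 | peroxyacetate of 2 | CC1=CC[C@@H](C(C)(OC)OOC(C)=O)CC1=O | intermediate
4 | (5R)-5-acetoxy-2-methylcyclohex-2-enone | CC1=CC[C@@H](OC(C)=O)CC1=O | intermediate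
5 | (5R)-5-hydroxy-2-methylcyclohex-2-enone | CC1=CC[C@@H](O)CC1=O | intermediate
6 | (5R)-5-(tert-butyldimethylsilyloxy)-2-methylcyclohex-2-enone | CC1=CC[C@@H](O[Si](C)(C)C(C)(C)C)CC1=O | intermediate
7 | 2-methylprop-2-en-1-ol | C=C(C)CO | starting material
8 | ethyl vinyl ether | C=COCC | starting material
9 | methallyl vinyl ether | C=C(C)COC=C | intermediate
10 | 4-methylpent-4-enal | C=C(C)CCC=O | intermediate
11 | iron-bound C9–C10 enolate of the Giese adduct (drawn as the anion; CMe2CH2CH2CHO chain on C5 trans to the C7 silyloxy group) | [O-]C1=C(C)[C@H](C(C)(C)CCC=O)C[C@@H](O[Si](C)(C)C(C)(C)C)C1 | intermediate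
12 | 7α-(tert-butyldimethylsilyloxy)-1α-hydroxy-4,4,10β-trimethyl-trans-decalin-9-one (5α-H) | O=C1C[C@H](O[Si](C)(C)C(C)(C)C)C[C@H]2C(C)(C)CC[C@H](O)[C@]12C | intermediate
13 | 1α-O-(phenoxythiocarbonyl) derivative of 12 | O=C1C[C@H](O[Si](C)(C)C(C)(C)C)C[C@H]2C(C)(C)CC[C@H](OC(=S)Oc3ccccc3)[C@]12C | intermediate
14 | 7α-(tert-butyldimethylsilyloxy)-4,4,10β-trimethyl-trans-decalin-9-one (5α-H) | O=C1C[C@H](O[Si](C)(C)C(C)(C)C)C[C@H]2C(C)(C)CCC[C@]12C | intermediate
15 | potassium C8–C9 enolate of 14 | [K+].[O-]C1=C[C@H](O[Si](C)(C)C(C)(C)C)C[C@H]2C(C)(C)CCC[C@]12C | intermediate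
16 | C9 enol triflate of 14 (Δ8(9)) | O=S(=O)(OC1=C[C@H](O[Si](C)(C)C(C)(C)C)C[C@H]2C(C)(C)CCC[C@]12C)C(F)(F)F | intermediate
17 | methyl hydrogen (R)-3-methylglutarate, (3R)-5-methoxy-3-methyl-5-oxopentanoic acid | COC(=O)C[C@H](C)CC(=O)O | starting material
18 | (3S)-5-hydroxy-3-methylpentanoic acid | OCC[C@H](C)CC(=O)O | intermediate
19 | (4S)-4-methyltetrahydro-2H-pyran-2-one | O=C1C[C@@H](C)CCO1 | intermediate
20 | trimethylsilyl (3R)-5-iodo-3-methylpentanoate | ICC[C@H](C)CC(=O)O[Si](C)(C)C | intermediate
21 | methyl (3R)-5-iodo-3-methylpentanoate | ICC[C@H](C)CC(=O)OC | intermediate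
22 | [(3R)-5-methoxy-3-methyl-5-oxopentyl]zinc iodide | I[Zn]CC[C@H](C)CC(=O)OC | intermediate
23 | methyl (13S)-7α-(tert-butyldimethylsilyloxy)-17-norlabd-8-en-15-oate | COC(=O)C[C@@H](C)CCC1=C[C@H](O[Si](C)(C)C(C)(C)C)C[C@H]2C(C)(C)CCC[C@]12C | intermediate
24 | 8β-boryl-9β-H adduct of 23 (monoalkylborane) | B[C@H]1[C@H](O[Si](C)(C)C(C)(C)C)C[C@H]2C(C)(C)CCC[C@]2(C)[C@@H]1CC[C@H](C)CC(=O)OC | intermediate
25 | methyl (13S)-7α-(tert-butyldimethylsilyloxy)-8β-hydroxy-9β-H-17-norlabdan-15-oate | O[C@H]1[C@H](O[Si](C)(C)C(C)(C)C)C[C@H]2C(C)(C)CCC[C@]2(C)[C@@H]1CC[C@H](C)CC(=O)OC | intermediate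
26 | methyl (13S)-7α-(tert-butyldimethylsilyloxy)-8-oxo-9β-H-17-norlabdan-15-oate | O=C1[C@H](O[Si](C)(C)C(C)(C)C)C[C@H]2C(C)(C)CCC[C@]2(C)[C@@H]1CC[C@H](C)CC(=O)OC | intermediate
27 | methyl (13S)-7α-(tert-butyldimethylsilyloxy)-8-oxo-17-norlabdan-15-oate (9α-H) | O=C1[C@H](O[Si](C)(C)C(C)(C)C)C[C@H]2C(C)(C)CCC[C@]2(C)[C@H]1CC[C@H](C)CC(=O)OC | intermediate
28 | methyl (13S)-7α-(tert-butyldimethylsilyloxy)labd-8(17)-en-15-oate | C=C1[C@H](O[Si](C)(C)C(C)(C)C)C[C@H]2C(C)(C)CCC[C@]2(C)[C@H]1CC[C@H](C)CC(=O)OC | intermediate
29 | methyl (13S)-7α-hydroxylabd-8(17)-en-15-oate | C=C1[C@H](O)C[C@H]2C(C)(C)CCC[C@]2(C)[C@H]1CC[C@H](C)CC(=O)OC | intermediate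
30 | methyl (13S)-7α-acetoxylabd-8(17)-en-15-oate (5S,7R,9R,10S,13S), CNP0223602.1 | C=C1[C@H](OC(C)=O)C[C@H]2C(C)(C)CCC[C@]2(C)[C@H]1CC[C@H](C)CC(=O)OC | target

## Step count and risks

Total step count: 17.
Longest linear sequence: 14 steps from (R)-carvone (steps 1, 2, 3, 5, 6, 7, 8, 11, 12, 13, 14, 15, 16, 17).

**Step 5.**
- Risk: the alcohol may protonate enolate 11 before it reaches the aldehyde. Ring closure may also stop at the cis ring fusion without later equilibration, or the facial bias at C5 may be weak.
- Fallback, from 6 and 10 back to 12: the two bond formations are separated. Aldehyde 10 is masked with HC(OMe)3 and catalytic TsOH in MeOH as 5,5-dimethoxy-2-methylpent-1-ene F1. This alkene is added to 6 under protic intermolecular hydrogen-atom-transfer Giese conditions (Fe(acac)3, PhSiH3, EtOH, 60 °C) to give the keto acetal F2, in which only C5 matters. PPTS in wet acetone frees the keto aldehyde F3. Ring A is then closed in a separate, reversible aldol reaction (K2CO3, MeOH, 0 °C), in which base, temperature and time can be tuned for the trans-fused 12.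

**Step 12.**
- Risk: hydroboration of the hindered trisubstituted alkene may be slow enough for reduction of the methyl ester to catch up. Boron and the silyloxy group are also anti-periplanar in 24 and may be lost together by β-elimination.
- Fallback, from 23 back to 27, so that 25, 26 and the equilibration are bypassed: buffered mCPBA (NaHCO3, CH2Cl2, 0 °C) converts 23 into the 8β,9β-epoxide F4, drawn as expected for attack anti to the silyloxy group. Cp2TiCl, made from Cp2TiCl2 and Mn dust in THF, opens the epoxide by single-electron transfer from trivalent titanium to the tertiary C9 radical. The planar radical erases the epoxide configuration at C9, and esters are inert to the reagent. 1,4-Cyclohexadiene should deliver hydrogen to the α face, anti to the C10 methyl group and to the 8β-titanoxy group, giving the 8β-hydroxy-9α-H alcohol F5. Dess–Martin oxidation of F5 gives 27.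

**Step 14.**
- Risk: enolisation towards C7 may compete with enolisation towards C9. This would erode the C7 configuration, because relief of the syn-diaxial strain drives both processes.
- Fallback, from 26 back to 27: equilibration is replaced by regiodefined enol ether formation and irreversible protonation. Me3SiOTf and Et3N (CH2Cl2, 0 °C) should give the more substituted Δ8(9) trimethylsilyl enol ether F6, since the alternative would place two bulky silyloxy groups cis on one double bond. Bu4NF buffered with AcOH (THF, −78 °C) then releases the enolate and protonates it axially on the α face, anti to the C10 methyl group, to give 27.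

## Further compounds

F1 | step 5 | 5,5-dimethoxy-2-methylpent-1-ene | C=C(C)CCC(OC)OC
F2 | step 5 | keto acetal: 5-(tert-butyldimethylsilyloxy)-3-(5,5-dimethoxy-2-methylpentan-2-yl)-2-methylcyclohexanone, 3,5-trans, C2 epimers | COC(CCC(C)(C)[C@@H]1C[C@@H](O[Si](C)(C)C(C)(C)C)CC(=O)C1C)OC
F3 | step 5 | keto aldehyde: 4-[5-(tert-butyldimethylsilyloxy)-2-methyl-3-oxocyclohexyl]-4-methylpentanal, ring substituents 1,5-trans, methyl-bearing carbon as epimers | O=CCCC(C)(C)[C@@H]1C[C@@H](O[Si](C)(C)C(C)(C)C)CC(=O)C1C
F4 | step 12 | methyl (13S)-7α-(tert-butyldimethylsilyloxy)-8β,9β-epoxy-17-norlabdan-15-oate | COC(=O)C[C@@H](C)CC[C@]12O[C@H]1[C@H](O[Si](C)(C)C(C)(C)C)C[C@H]1C(C)(C)CCC[C@]21C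
F5 | step 12 | methyl (13S)-7α-(tert-butyldimethylsilyloxy)-8β-hydroxy-17-norlabdan-15-oate (9α-H) | O[C@H]1[C@H](O[Si](C)(C)C(C)(C)C)C[C@H]2C(C)(C)CCC[C@]2(C)[C@H]1CC[C@H](C)CC(=O)OC
F6 | step 14 | methyl (13S)-7α-(tert-butyldimethylsilyloxy)-8-(trimethylsilyloxy)-17-norlabd-8-en-15-oate | COC(=O)C[C@@H](C)CCC1=C(O[Si](C)(C)C)[C@H](O[Si](C)(C)C(C)(C)C)C[C@H]2C(C)(C)CCC[C@]12C
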